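**Three neighbours.** Each flask is a neighbour of the next: the same charges and the same time, in a different bath. Amounts below are fractions of the substrate charged.

| flask | substrate | catalyst | temperature | time |
|---|---|---|---|---|
| red | 0.20 M | 20 mol% | 85 °C | 40 min |
| blue | 0.20 M | 20 mol% | 100 °C | 40 min |
| green | 0.20 M | 20 mol% | 70 °C | 40 min |

    substrate → uncatalysed product (k1 = 0.00313 /min, Ea1 = 112 kJ/mol)
    substrate + catalyst → catalyst + target (k2 = 29.6 /M/min, Ea2 = 59.0 kJ/mol)
    target ⇌ isomer of the product (K3 = 1.62, k3 = 0.0496 /min, Ea3 = 98.0 kJ/mol, ΔH3 = −34.0 kJ/mol)
    (constants at 100 °C)

- the list of constants is for 100 °C, to be carried to other temperatures by the activation energies and enthalpies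

- the best flask by amount of target, in percent of the substrate charged; "all alike" if 1.5 percentage points covers them all (red / blue / green / all alike)
- amount of target at the end, in percent of the substrate charged, red
- amount of target at the end, in percent of the substrate charged, blue
- amount of target at the end, in percent of the substrate charged, green

**Fastest rung.** The catalyst comes back from each turn, so substrate decays in a pseudo-first-order way. In green, the coolest flask, its mean life is 4.45 min. That is also the mean birth time of target, the curve of its formation replaced by one moment.

**Middle rung.** Target and isomer of the product approach their balance with the sum of the forward and back constants. In green the equilibrium constant becomes 4.22, which puts the balance at a target fraction of 19.1%. The relaxation time is 258 min, longer than the 40 min allowed.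

**Slowest rung.** The uncatalysed step in green has the constant 1.33 × 10⁻⁴ /min, far slower than the catalysed decay. It takes a fraction of about 0.0594% of the substrate, and this reckoning drops it.

**Relaxation count.** The quantity that carries the argument is the relaxation count, the time allowed less the birth time, divided by the relaxation time: 0.138 for green. The gap between a full charge of target and the balance fraction shrinks by e to the minus count, here a factor of 0.871. This reckoning therefore gives green 89.6%. Ignoring the birth time would lower that by 1.2 percentage points.

The same steps give red a count of 0.700 and a target fraction of 63.8%. Blue gets a count of 3.14 and a target fraction of 40.8%.

**The forecast.** It names green as best, with 63.7% in red, 40.7% in blue and 89.5% in green, the yield being "set almost entirely by how far it isomerises afterwards".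

**The result.** The simulation gives green as best, with 63.7% in red, 40.7% in blue and 89.5% in green.

**Blue's loss.** Struck out, the isomerisation would leave blue with 99.7% of target instead of 40.7%. Blue's count of 3.14 is larger than green's 0.138, so blue ends close to thermodynamic control and green remains under kinetic control. Green run at 95 °C has a count of 1.92, above red's and below blue's, and that neighbour ends with 44.2% of target.

(The constants used here are invented; the flask was simulated.)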